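**Retrosynthetic overview**
- The ester bond at the C4 oxygen is cut first. This gives 3-hydroxy-3-methylbutanoic acid, carried as its triethylsilyl ether acid chloride, and the free 4-hydroxy-2-pyranone.
- Ring A (O1, C2–C6) is the only ring to be made. It is opened at O1–C2 to an acyclic methyl 3,5-dioxo ester and is closed late by base-induced lactonisation.
- The chain is cut at C5–C6. This bond joins an unsubstituted, enolisable C5 to the phenyl-bearing carbonyl carbon C6, and it lies well away from C3, which carries the quaternary carbon of the 2-methylbut-3-en-2-yl group. The strategy rests on making the last C–C bond at this open end while C3 is masked as an enolate.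
- The β-keto ester precursor comes from C-acetylation of methyl 3,3-dimethylpent-4-enoate, which supplies C2, C3 and the complete C3 side chain.

Key step: step 2

Remark: the target has no stereocentre. The two β-keto ester intermediates each have one configurationally labile α-carbon, are handled as racemates and are drawn as keto tautomers.

**Step 1**
Reactants: 1 methyl 3,3-dimethylpent-4-enoate; 2 1-acetylimidazole
Product: 4 racemic methyl 2-acetyl-3,3-dimethylpent-4-enoate, via lithium enolate 3 (not isolated)
Conditions: 1 (2.1 equiv), LiN(i-Pr)2 (2.0 equiv), THF, −78 °C; 2 (1.0 equiv), −78 → 0 °C; cold 1 M HCl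
Reagents that add atoms: none
Why: This is a crossed Claisen condensation of a preformed lithium ester enolate with an N-acylimidazole, in which the neopentyl-type α-carbon of 3 slows self-condensation at −78 °C, the imidazolide leaving group favours C- over O-acylation, the surplus enolate absorbs the acidic proton of the product, and the new α-stereocentre forms without control as a racemate, which does not matter because it becomes sp2 in step 3.

**Step 2**
Reactants: 4 racemic methyl 2-acetyl-3,3-dimethylpent-4-enoate; 5 N-methoxy-N-methylbenzamide
Product: 9 racemic methyl 2-(2-methylbut-3-en-2-yl)-3,5-dioxo-5-phenylpentanoate, via sodium enolate 6 (not isolated), via sodium lithium dianion 7 (not isolated), via chelated tetrahedral adduct 8 (not isolated)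
Conditions: NaH (1.1 equiv), THF, 0 °C → rt until H2 evolution ends; n-BuLi (1.05 equiv), 0 °C; 5 (0.9 equiv), −78 → 0 °C; cold 1 M HCl
Reagents that add atoms: none
Why: NaH removes the doubly activated methine proton of 4 to give sodium enolate 6, n-BuLi then takes a proton from the acetyl CH3 to give the 1,3-dianion 7, and the terminal carbanion of 7 (future C5) adds to the amide carbonyl of 5 (future C6), which makes the C5–C6 bond. The adduct 8 is held as a five-membered lithium chelate between the alkoxide oxygen and the N-methoxy oxygen and collapses only on acid quench, so the far more acidic 1,3-diketone never meets unreacted 7 and a second addition is excluded. The closest known reaction type is the γ-acylation of β-keto ester 1,3-dianions by esters or N-methoxy-N-methylamides (Weinreb ketone synthesis), which is established for 2-alkyl acetoacetates. No ring is closed in this step. No new stereocentre is set, because the only stereocentre of 9, the α-carbon (future C3), is planar in 6 to 8, returns as a racemate on protonation and is erased in step 3. The step needs a single acylation at the terminal carbon rather than at the inner carbon or at oxygen, and this is secured because the last-formed, least stabilised carbanion is by far the more nucleophilic site and the 2-methylbut-3-en-2-yl group further screens the inner carbon.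

**Step 3**
Reactants: 9 racemic methyl 2-(2-methylbut-3-en-2-yl)-3,5-dioxo-5-phenylpentanoate
Product: 10 4-hydroxy-3-(2-methylbut-3-en-2-yl)-6-phenyl-2H-pyran-2-one
Conditions: DBU (1.5 equiv), toluene, reflux; 1 M HCl
Reagents that add atoms: none
Why: This is a base-induced lactonisation (intramolecular transesterification, 6-exo-trig addition–elimination) in which DBU enolises the benzoyl carbonyl, the enolate oxygen on C6 attacks the ester carbonyl C2 and expels methoxide, and formation of the acidic, fully conjugated 4-hydroxy-2-pyranone drives closure of ring A while the vinyl group and the quaternary carbon are untouched and the α-stereocentre disappears.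

**Step 4**
Reactants: 11 3-hydroxy-3-methylbutanoic acid
Product: 12 triethylsilyl 3-methyl-3-[(triethylsilyl)oxy]butanoate
Conditions: Et3SiOTf (2.3 equiv), 2,6-lutidine (3 equiv), CH2Cl2, 0 °C → rt; pentane, quick cold aq. NaHCO3 wash, bulb-to-bulb distillation
Reagents that add atoms: triethylsilyl trifluoromethanesulfonate, CC[Si](CC)(CC)OS(=O)(=O)C(F)(F)F
Why: This is an exhaustive silylation with a silyl triflate and a hindered pyridine base, in which the triflate is reactive enough for the tertiary alcohol and also turns the acid into the silyl ester needed for step 5, with no stereocentre involved.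

**Step 5**
Reactants: 12 triethylsilyl 3-methyl-3-[(triethylsilyl)oxy]butanoate
Product: 13 3-methyl-3-[(triethylsilyl)oxy]butanoyl chloride
Conditions: (COCl)2 (1.1 equiv), DMF (cat.), CH2Cl2, 0 °C → rt; volatiles including Et3SiCl removed in vacuo, used crude
Reagents that add atoms: oxalyl chloride, O=C(Cl)C(=O)Cl
Why: This is the known conversion of a silyl ester into an acid chloride with oxalyl chloride and catalytic DMF (Vilsmeier-type chloroiminium activation), in which the ester oxygen attacks the chloroiminium salt and chloride carries off the silyl group, so no HCl is formed and the acid-labile tertiary silyl ether should survive.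

**Step 6**
Reactants: 10 4-hydroxy-3-(2-methylbut-3-en-2-yl)-6-phenyl-2H-pyran-2-one; 13 3-methyl-3-[(triethylsilyl)oxy]butanoyl chloride
Product: 14 3-(2-methylbut-3-en-2-yl)-2-oxo-6-phenyl-2H-pyran-4-yl 3-methyl-3-[(triethylsilyl)oxy]butanoate
Conditions: pyridine (3 equiv), DMAP (cat.), CH2Cl2, 0 °C → rt
Reagents that add atoms: none
Why: This is an O-acylation of a vinylogous acid with an acid chloride under nucleophilic catalysis (Einhorn-type acylation), in which the fully substituted C3 blocks the usual O-to-C acyl shift, reversible acyl transfer should favour the more stable 4-acyloxy-2-pyranone over the 2-acyloxy-4-pyranone, and the weak base limits β-elimination of the silyloxy group.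

**Step 7**
Reactants: 14 3-(2-methylbut-3-en-2-yl)-2-oxo-6-phenyl-2H-pyran-4-yl 3-methyl-3-[(triethylsilyl)oxy]butanoate
Product: 15 3-(2-methylbut-3-en-2-yl)-2-oxo-6-phenyl-2H-pyran-4-yl 3-hydroxy-3-methylbutanoate (target, CNP0160044.0)
Conditions: HF·pyridine, pyridine, THF, 0 °C → rt (plastic vessel); pH 7 phosphate buffer
Reagents that add atoms: none
Why: This is a fluoride-driven silyl ether cleavage in a buffered, weakly acidic medium, in which formation of the strong Si–F bond removes the triethylsilyl group while the absence of basic or strongly nucleophilic species should spare the activated enol ester, the lactone, the vinyl group and the tertiary alcohol.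

**Compound list**
1 | methyl 3,3-dimethylpent-4-enoate | C=CC(C)(C)CC(=O)OC | starting material
2 | 1-acetylimidazole | CC(=O)n1ccnc1 | starting material
3 | lithium 1-methoxy-3,3-dimethylpenta-1,4-dien-1-olate (lithium enolate of 1) | C=CC(C)(C)C=C(OC)[O-].[Li+] | intermediate
4 | racemic methyl 2-acetyl-3,3-dimethylpent-4-enoate | C=CC(C)(C)C(C(C)=O)C(=O)OC | intermediate
5 | N-methoxy-N-methylbenzamide | CON(C)C(=O)c1ccccc1 | starting material
6 | sodium 3-(methoxycarbonyl)-4,4-dimethylhexa-2,5-dien-2-olate (sodium enolate of 4) | C=CC(C)(C)C(C(=O)OC)=C(C)[O-].[Na+] | intermediate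
7 | sodium lithium 1,3-dianion of 4 (inner enolate plus terminal CH2 carbanion) | C=CC(C)(C)C(C(=O)OC)=C([CH2-])[O-].[Na+].[Li+] | intermediate
8 | tetrahedral adduct of 7 to 5 (inner enolate, alkoxide chelated through the N-methoxy oxygen) | C=CC(C)(C)C(C(=O)OC)=C([O-])CC([O-])(N(C)OC)c1ccccc1.[Na+].[Li+] | intermediate
9 | racemic methyl 2-(2-methylbut-3-en-2-yl)-3,5-dioxo-5-phenylpentanoate | C=CC(C)(C)C(C(=O)OC)C(=O)CC(=O)c1ccccc1 | intermediate
10 | 4-hydroxy-3-(2-methylbut-3-en-2-yl)-6-phenyl-2H-pyran-2-one | C=CC(C)(C)c1c(O)cc(-c2ccccc2)oc1=O | intermediate
11 | 3-hydroxy-3-methylbutanoic acid | CC(C)(O)CC(=O)O | starting material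
12 | triethylsilyl 3-methyl-3-[(triethylsilyl)oxy]butanoate | CC[Si](CC)(CC)OC(=O)CC(C)(C)O[Si](CC)(CC)CC | intermediate
13 | 3-methyl-3-[(triethylsilyl)oxy]butanoyl chloride | CC[Si](CC)(CC)OC(C)(C)CC(=O)Cl | intermediate
14 | 3-(2-methylbut-3-en-2-yl)-2-oxo-6-phenyl-2H-pyran-4-yl 3-methyl-3-[(triethylsilyl)oxy]butanoate | C=CC(C)(C)c1c(OC(=O)CC(C)(C)O[Si](CC)(CC)CC)cc(-c2ccccc2)oc1=O | intermediate
15 | 3-(2-methylbut-3-en-2-yl)-2-oxo-6-phenyl-2H-pyran-4-yl 3-hydroxy-3-methylbutanoate | C=CC(C)(C)c1c(OC(=O)CC(C)(C)O)cc(-c2ccccc2)oc1=O | target

**Total step count:** 7
**Longest linear sequence:** 5 steps (steps 1, 2, 3, 6, 7). The side branch (steps 4 and 5) joins at step 6.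

**Steps most likely to fail**

1. **Step 2.** Removal of the congested methine proton of 4 may be slow or incomplete. n-BuLi would then add to the free ketone or ester, and proton exchange between mono- and dianion would lower the conversion.
   - Fallback: the order of events is changed. The pyranone is built without its C3 substituent, which is then delivered by a [3,3] shift. The fallback sets out from 5.
   - Methyl acetoacetate is deprotonated twice (NaH, then n-BuLi, THF, 0 °C) to the sodium lithium dianion of methyl acetoacetate F1.
   - This unhindered dianion is acylated with 5 to give methyl 3,5-dioxo-5-phenylpentanoate F2.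
   - DBU in hot toluene closes F2 to 4-hydroxy-6-phenyl-2H-pyran-2-one F3.
   - A Mitsunobu reaction with 3-methylbut-2-en-1-ol (PPh3, diisopropyl azodicarboxylate, THF) gives 4-[(3-methylbut-2-en-1-yl)oxy]-6-phenyl-2H-pyran-2-one F4.
   - A thermal Claisen rearrangement across C3=C4–O (toluene, sealed tube) moves the allyl unit with inversion onto C3. The fallback comes back to the route at 10.

2. **Step 1.** Proton transfer from the acetyl group of 2 to the hindered enolate, or acylation at oxygen, may outrun C–C bond formation at the neopentyl-type carbon.
   - Fallback: the acyl transfer is replaced by an aldol addition followed by oxidation. The fallback sets out from 1.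
   - Enolate 3 is generated as before and added at −78 °C to acetaldehyde, a small and much more electrophilic partner. This gives methyl 2-(1-hydroxyethyl)-3,3-dimethylpent-4-enoate F5 as a mixture of racemic diastereomers.
   - Dess–Martin oxidation (CH2Cl2, rt) removes the carbinol stereocentre. The fallback comes back to the route at 4.

3. **Step 7.** The side-chain ester behaves as a vinylogous anhydride. Acyl–oxygen cleavage by fluoride, pyridine or water during desilylation or work-up may therefore compete, as may acid-induced dehydration of the tertiary alcohol.
   - Fallback: the protecting group is left out altogether. The fallback sets out from 10 and 11.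
   - The two are joined directly by a Steglich esterification (N-(3-dimethylaminopropyl)-N′-ethylcarbodiimide hydrochloride, catalytic DMAP, CH2Cl2, 0 °C → rt).
   - The hindered tertiary hydroxyl of 11 should be too poor an acyl acceptor to compete. The fallback comes back to the route at 15 and makes no new compound (F0).

**Further compounds**
F1 | step 2 | sodium lithium dianion of methyl acetoacetate | [CH2-]C([O-])=CC(=O)OC.[Na+].[Li+]
F2 | step 2 | methyl 3,5-dioxo-5-phenylpentanoate | COC(=O)CC(=O)CC(=O)c1ccccc1
F3 | step 2 | 4-hydroxy-6-phenyl-2H-pyran-2-one | O=c1cc(O)cc(-c2ccccc2)o1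
F4 | step 2 | 4-[(3-methylbut-2-en-1-yl)oxy]-6-phenyl-2H-pyran-2-one | CC(C)=CCOc1cc(-c2ccccc2)oc(=O)c1
F5 | step 1 | methyl 2-(1-hydroxyethyl)-3,3-dimethylpent-4-enoate (racemic, mixture of diastereomers) | C=CC(C)(C)C(C(C)O)C(=O)OC
F0 | step 7 | none | none
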